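**Retrosynthetic overview**
1. Target ⇒ (allylic oxidation, alkyne semi-hydrogenation) chromene propargylic diol ⇒ cut the pyran O–C2 bond to an open (E,E)-dienone-phenol; a catalyst-controlled o-quinone methide oxa-6π closure re-forms it and sets C2.
2. Dienone-phenol ⇒ vinylogous aldol condensation of a salicylaldehyde (from 4-methoxy-2-methylphenol) with a β,β-dimethyl enone ⇒ isobutenyllithium + a cis-fused δ-lactone.
3. δ-Lactone ⇒ alkynylation/lactonisation of a cis aldehyde-acid ⇒ ozonolysis of an enantioenriched silyl enol ether ⇒ chiral lithium amide desymmetrisation of meso cis-1,5-dimethylbicyclo[3.3.0]octan-3-one (fixes both quaternary carbons).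
4. Meso ketone ⇒ dichloroketene [2+2] on 1,2-dimethylcyclopentene, CH2N2 ring expansion, dechlorination.
5. Ring order: cyclopentane (bought) → cyclobutanone → second cyclopentanone (later cleaved) → temporary δ-lactone → 2H-pyran ring of the chromene last.

Assumption: 1,2-dimethylcyclopentene is bought; the sense of induction of the (R,R)-amide (step 4) and of the quinine-derived squaramide (step 10) is assumed as drawn and not predicted – if either is opposite, the (S,S)-amide or the quinidine-derived pseudo-enantiomer is used and nothing else changes.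

**Step 1**
Reactants: 1 1,2-dimethylcyclopentene; 2 trichloroacetyl chloride
Product: 4 (±)-cis-7,7-dichloro-1,5-dimethylbicyclo[3.2.0]heptan-6-one, via dichloroketene 3 (not isolated)
Conditions: activated Zn dust, POCl3, Et2O, sonication, 15–20 °C
Reagents that add atoms: none
Why: Zinc dechlorination of 2 gives dichloroketene, whose suprafacial ketene–alkene [2+2] cycloaddition to the electron-rich tetrasubstituted alkene forces the two angular methyls cis.

**Step 2**
Reactants: 4 (±)-cis-7,7-dichloro-1,5-dimethylbicyclo[3.2.0]heptan-6-one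
Product: 5 (±)-cis-2,2-dichloro-1,5-dimethylbicyclo[3.3.0]octan-3-one
Conditions: CH2N2, Et2O, MeOH (cat.), 0 °C to rt
Reagents that add atoms: diazomethane, C=[N+]=[N-]
Why: Diazomethane ring expansion of an α,α-dichlorocyclobutanone, in which the non-chlorinated, more electron-rich α-carbon migrates so that CH2 enters between C=O and the bridgehead.

**Step 3**
Reactants: 5 (±)-cis-2,2-dichloro-1,5-dimethylbicyclo[3.3.0]octan-3-one
Product: 6 cis-1,5-dimethylbicyclo[3.3.0]octan-3-one (meso)
Conditions: Zn dust, AcOH, 70 °C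
Reagents that add atoms: none
Why: Reductive dehalogenation of the α,α-dichloro ketone through zinc enolates removes both chlorines and leaves the meso ketone without touching the ring fusion.

**Step 4**
Reactants: 6 cis-1,5-dimethylbicyclo[3.3.0]octan-3-one
Product: 8 (1R,5S)-1,5-dimethyl-3-(trimethylsilyloxy)bicyclo[3.3.0]oct-2-ene, via lithium enolate 7 (not isolated)
Conditions: LiN[(R)-CH(CH3)Ph]2 (from (R,R)-bis(1-phenylethyl)amine and n-BuLi), LiCl, THF, −100 °C; TMSCl, −100 to −78 °C
Reagents that add atoms: chlorotrimethylsilane, C[Si](C)(C)Cl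
Why: Enantiotopos-selective deprotonation of a meso ketone by a C2-symmetric chiral lithium amide followed by O-silylation; choosing one of the two enantiotopic α-CH2 groups fixes the absolute configuration of both quaternary carbons at once.

**Step 5**
Reactants: 8 (1R,5S)-1,5-dimethyl-3-(trimethylsilyloxy)bicyclo[3.3.0]oct-2-ene
Product: 9 2-[(1S,2S)-2-formyl-1,2-dimethylcyclopentyl]acetic acid
Conditions: O3, CH2Cl2, −78 °C; Me2S, −78 °C to rt; H2O
Reagents that add atoms: ozone, [O-][O+]=O
Why: Ozonolysis (Criegee cleavage) of the silyl enol ether gives the aldehyde on the ring carbon and, after hydrolysis of the silyl ester, the acid on the CH2 arm, with both quaternary centres untouched (9 may sit as its cyclic hydroxy-lactone tautomer).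

**Step 6**
Reactants: 9 2-[(1S,2S)-2-formyl-1,2-dimethylcyclopentyl]acetic acid; 10 2-methylbut-3-yn-2-ol
Product: 13 (4aS,7aS)-1-(3-hydroxy-3-methylbut-1-yn-1-yl)-4a,7a-dimethylhexahydrocyclopenta[c]pyran-3(1H)-one (C1 epimers), via dilithiated alkynol 11 (not isolated), via hydroxy acid 12 (not isolated)
Conditions: 10 (3.2 equiv), n-BuLi (2 equiv per 10), THF, −78 to 0 °C; add 9, −78 to 0 °C; aq. HCl; TsOH (cat.), PhMe, rt
Reagents that add atoms: none
Why: 1,2-Addition of a lithium acetylide to the non-enolisable neopentyl aldehyde (the carboxylate is inert) and acid-catalysed δ-lactonisation across the cis arms; the new carbinol centre forms as an epimer mixture that step 12 erases.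

**Step 7**
Reactants: 13 the δ-lactone; 14 1-bromo-2-methylprop-1-ene
Product: 16 1-[(1S,2S)-2-(1,4-dihydroxy-4-methylpent-2-yn-1-yl)-1,2-dimethylcyclopentyl]-4-methylpent-3-en-2-one (carbinol epimers), via (2-methylprop-1-enyl)lithium 15 (not isolated)
Conditions: 14, t-BuLi (2 equiv per 14), THF/Et2O, −78 °C; add 13 (2.05 equiv of 15 per 13), −78 °C; aq. NH4Cl at −78 °C
Reagents that add atoms: none
Why: Mono-addition of an alkenyllithium to a lactone at −78 °C (the lithium lactolate survives until the cold quench) gives the β,β-dimethyl enone and frees the propargylic alcohol; the first equivalent only deprotonates the tertiary OH.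

**Step 8**
Reactants: 17 4-methoxy-2-methylphenol
Product: 18 2-hydroxy-5-methoxy-3-methylbenzaldehyde
Conditions: MgCl2, Et3N, (CH2O)n, MeCN, reflux; aq. HCl
Reagents that add atoms: formaldehyde (as paraformaldehyde), C=O
Why: Magnesium-phenoxide-directed ortho-formylation in which only the free ortho position reacts and a second formaldehyde accepts the hydride.

**Step 9**
Reactants: 16 the hydroxy enone; 18 2-hydroxy-5-methoxy-3-methylbenzaldehyde
Product: 19 (3E,5E)-1-[(1S,2S)-2-(1,4-dihydroxy-4-methylpent-2-yn-1-yl)-1,2-dimethylcyclopentyl]-6-(2-hydroxy-5-methoxy-3-methylphenyl)-4-methylhexa-3,5-dien-2-one (carbinol epimers)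
Conditions: KOH (4 equiv), MeOH, 0 °C to rt, dark; AcOH, 0 °C
Reagents that add atoms: none
Why: Vinylogous Claisen–Schmidt (aldol) condensation: the α'-CH2 is neopentyl, so the extended dienolate forms and reversible aldol/dehydration funnels to the fully conjugated (E,E)-dienone, which stays open as its phenolate in strong base and is isolated after cold neutralisation.

**Step 10**
Reactants: 19 the (E,E)-dienone-phenol
Product: 21 1-[(1S,2S)-2-(1,4-dihydroxy-4-methylpent-2-yn-1-yl)-1,2-dimethylcyclopentyl]-3-[(2R)-6-methoxy-2,8-dimethyl-2H-chromen-2-yl]propan-2-one (carbinol epimers), via o-quinone methide 20 (not isolated)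
Conditions: 3-{[3,5-bis(trifluoromethyl)phenyl]amino}-4-{[(8α,9S)-6'-methoxycinchonan-9-yl]amino}cyclobut-3-ene-1,2-dione (quinine-derived squaramide, 10 mol%), PhMe, 4 Å MS, 40 °C, dark
Reagents that add atoms: none
Why: Proposed new method: catalytic enantioselective cycloisomerisation of an (E,E)-2-dienonylphenol to a 2,2-disubstituted 2H-chromene – the quinuclidine nitrogen deprotonates the phenol, the vinylogous phenolate/dienolate is reprotonated at the carbon α to the ketone to give o-quinone methide 20 in which the former E C=C is a freely rotating single bond, and catalyst-bound 20 (squaramide N–H to the side-chain ketone, quinuclidinium N–H to the quinone methide oxygen) closes by oxa-6π electrocyclisation on one face to form the O–C2 bond and set (2R); the closed neutral ketone is expected to be the thermodynamic product and reopening would need enolisation of a simple ketone by a weak base; the closest known reaction types are the amine–squaramide-catalysed intramolecular oxa-Michael addition of phenols to enones (chromans) and the thermal or base-promoted o-quinone methide oxa-6π closure of racemic chromene synthesis.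

**Step 11**
Reactants: 21 the chromene propargylic diol
Product: 22 1-[(1S,2S)-2-[(2Z)-1,4-dihydroxy-4-methylpent-2-en-1-yl]-1,2-dimethylcyclopentyl]-3-[(2R)-6-methoxy-2,8-dimethyl-2H-chromen-2-yl]propan-2-one (carbinol epimers)
Conditions: H2 (1 atm), Pd on CaCO3 poisoned with Pb(OAc)2 (Lindlar catalyst), quinoline, EtOAc, rt
Reagents that add atoms: none
Why: Lindlar semi-hydrogenation adds H2 syn to the alkyne to give the Z-alkene, while the poisoned catalyst leaves the chromene C3=C4 bond and the ketone alone.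

**Step 12**
Reactants: 22 the (Z)-ene-1,4-diol
Product: 23 (2Z)-4-hydroxy-1-[(1S,2S)-2-{3-[(2R)-6-methoxy-2,8-dimethyl-2H-chromen-2-yl]-2-oxopropyl}-1,2-dimethylcyclopentyl]-4-methylpent-2-en-1-one (target)
Conditions: Dess–Martin periodinane, CH2Cl2, 0 °C
Reagents that add atoms: none
Why: Dess–Martin oxidation of the secondary allylic alcohol (tertiary alcohol inert) under near-neutral conditions keeps the Z geometry and the acid- and base-sensitive β-aryloxy ketone, and merges both carbinol epimers into the single target.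

**Compound list**
1 | 1,2-dimethylcyclopentene | CC1=C(C)CCC1 | starting material
2 | trichloroacetyl chloride | ClC(=O)C(Cl)(Cl)Cl | starting material
3 | dichloroketene | ClC(Cl)=C=O | intermediate
4 | (±)-cis-7,7-dichloro-1,5-dimethylbicyclo[3.2.0]heptan-6-one (racemic, one enantiomer drawn) | ClC1(Cl)[C@]2(C)CCC[C@]2(C)C1=O | intermediate
5 | (±)-cis-2,2-dichloro-1,5-dimethylbicyclo[3.3.0]octan-3-one (racemic, one enantiomer drawn) | ClC1(Cl)[C@]2(C)CCC[C@]2(C)CC1=O | intermediate
6 | cis-1,5-dimethylbicyclo[3.3.0]octan-3-one (meso) | O=C1C[C@]2(C)CCC[C@]2(C)C1 | intermediate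
7 | lithium (1R,5S)-1,5-dimethylbicyclo[3.3.0]oct-2-en-3-olate | C1[C@]2(C)CCC[C@]2(C)C=C1[O-].[Li+] | intermediate
8 | (1R,5S)-1,5-dimethyl-3-(trimethylsilyloxy)bicyclo[3.3.0]oct-2-ene | C1[C@]2(C)CCC[C@]2(C)C=C1O[Si](C)(C)C | intermediate
9 | 2-[(1S,2S)-2-formyl-1,2-dimethylcyclopentyl]acetic acid | OC(=O)C[C@]1(C)CCC[C@]1(C)C=O | intermediate
10 | 2-methylbut-3-yn-2-ol | CC(C)(O)C#C | starting material
11 | O,C-dilithiated 2-methylbut-3-yn-2-ol | [Li+].[Li+].[O-]C(C)(C)C#[C-] | intermediate
12 | 2-[(1S,2S)-2-(1,4-dihydroxy-4-methylpent-2-yn-1-yl)-1,2-dimethylcyclopentyl]acetic acid (carbinol epimers) | OC(=O)C[C@]1(C)CCC[C@]1(C)C(O)C#CC(C)(C)O | intermediate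
13 | (4aS,7aS)-1-(3-hydroxy-3-methylbut-1-yn-1-yl)-4a,7a-dimethylhexahydrocyclopenta[c]pyran-3(1H)-one (cis-fused δ-lactone, C1 epimers) | O=C1C[C@]2(C)CCC[C@]2(C)C(C#CC(C)(C)O)O1 | intermediate
14 | 1-bromo-2-methylprop-1-ene | CC(C)=CBr | starting material
15 | (2-methylprop-1-en-1-yl)lithium | [Li]C=C(C)C | intermediate
16 | 1-[(1S,2S)-2-(1,4-dihydroxy-4-methylpent-2-yn-1-yl)-1,2-dimethylcyclopentyl]-4-methylpent-3-en-2-one (carbinol epimers) | CC(C)=CC(=O)C[C@]1(C)CCC[C@]1(C)C(O)C#CC(C)(C)O | intermediate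
17 | 4-methoxy-2-methylphenol | COc1ccc(O)c(C)c1 | starting material
18 | 2-hydroxy-5-methoxy-3-methylbenzaldehyde | COc1cc(C)c(O)c(C=O)c1 | intermediate
19 | (3E,5E)-1-[(1S,2S)-2-(1,4-dihydroxy-4-methylpent-2-yn-1-yl)-1,2-dimethylcyclopentyl]-6-(2-hydroxy-5-methoxy-3-methylphenyl)-4-methylhexa-3,5-dien-2-one (carbinol epimers) | COc1cc(C)c(O)c(/C=C/C(C)=C/C(=O)C[C@]2(C)CCC[C@]2(C)C(O)C#CC(C)(C)O)c1 | intermediate
20 | 6-[6-{(1S,2S)-2-(1,4-dihydroxy-4-methylpent-2-yn-1-yl)-1,2-dimethylcyclopentyl}-3-methyl-5-oxohex-2-en-1-ylidene]-4-methoxy-2-methylcyclohexa-2,4-dien-1-one (o-quinone methide tautomer of 19) | COC1=CC(=CC=C(C)CC(=O)C[C@]2(C)CCC[C@]2(C)C(O)C#CC(C)(C)O)C(=O)C(C)=C1 | intermediate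
21 | 1-[(1S,2S)-2-(1,4-dihydroxy-4-methylpent-2-yn-1-yl)-1,2-dimethylcyclopentyl]-3-[(2R)-6-methoxy-2,8-dimethyl-2H-chromen-2-yl]propan-2-one (carbinol epimers) | COc1cc(C)c2c(c1)C=C[C@@](C)(CC(=O)C[C@]1(C)CCC[C@]1(C)C(O)C#CC(C)(C)O)O2 | intermediate
22 | 1-[(1S,2S)-2-[(2Z)-1,4-dihydroxy-4-methylpent-2-en-1-yl]-1,2-dimethylcyclopentyl]-3-[(2R)-6-methoxy-2,8-dimethyl-2H-chromen-2-yl]propan-2-one (carbinol epimers) | COc1cc(C)c2c(c1)C=C[C@@](C)(CC(=O)C[C@]1(C)CCC[C@]1(C)C(O)/C=C\C(C)(C)O)O2 | intermediate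
23 | (2Z)-4-hydroxy-1-[(1S,2S)-2-{3-[(2R)-6-methoxy-2,8-dimethyl-2H-chromen-2-yl]-2-oxopropyl}-1,2-dimethylcyclopentyl]-4-methylpent-2-en-1-one | COc1cc(C)c2c(c1)C=C[C@@](C)(CC(=O)C[C@]1(C)CCC[C@]1(C)C(=O)/C=C\C(C)(C)O)O2 | target

**Step count**
Total: 12 steps. Longest linear sequence: 11 steps (1–7, then 9–12); step 8 is a one-step branch.

**Three steps most likely to fail**

Step 10 (new reaction). The rate, the position of the open/closed equilibrium and the facial control at C2 are all unproven. The fallback sets out from 19 and comes back at 21. Heating 19 with pyridine in toluene at 110 °C, the non-selective base/heat-promoted tautomerisation and oxa-6π closure of classical chromene synthesis, gives 21 together with its C2 epimer 1-[(1S,2S)-2-(1,4-dihydroxy-4-methylpent-2-yn-1-yl)-1,2-dimethylcyclopentyl]-3-[(2S)-6-methoxy-2,8-dimethyl-2H-chromen-2-yl]propan-2-one F10. The epimers are separated by preparative HPLC on an amylose tris(3,5-dimethylphenylcarbamate) phase and 21 goes on to step 11.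

Step 4. Discrimination of the enantiotopic CH2 groups next to two quaternary bridgeheads may be modest. The fallback sets out from 6 and comes back at 9, replacing asymmetric deprotonation by classical resolution. LiN(i-Pr)2/TMSCl gives the racemic enol ether, that is 8 mixed with its mirror image (1S,5R)-1,5-dimethyl-3-(trimethylsilyloxy)bicyclo[3.3.0]oct-2-ene F1. Ozonolysis as in step 5 gives 9 mixed with its antipode 2-[(1R,2R)-2-formyl-1,2-dimethylcyclopentyl]acetic acid F2. Fractional crystallisation with N,N-dimethyl-1-phenylethylamine (the enantiomer whose salt with 9 is the less soluble; a tertiary amine, so no imine forms) gives the salt N,N-dimethyl-1-phenylethylammonium 2-[(1S,2S)-2-formyl-1,2-dimethylcyclopentyl]acetate F3. The diastereomeric salt N,N-dimethyl-1-phenylethylammonium 2-[(1R,2R)-2-formyl-1,2-dimethylcyclopentyl]acetate F4 stays in the mother liquor. Aqueous HCl frees 9 from F3.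

Step 9. α'-Aldol reaction, retro-aldol loss of acetone from 16, or oxa-Michael/aldol annulation of the free salicylaldehyde to a 3-acylchromene could compete. The fallback sets out from 13 and 18 and comes back at 19, forming the C3–C4 bond instead of C5–C6 with the phenol protected.
- MeLi (−78 °C) opens 13 to 1-[(1S,2S)-2-(1,4-dihydroxy-4-methylpent-2-yn-1-yl)-1,2-dimethylcyclopentyl]propan-2-one F5.
- 18 condenses with acetone (NaOH) to (E)-4-(2-hydroxy-5-methoxy-3-methylphenyl)but-3-en-2-one F6, which TBSCl/imidazole converts into (E)-4-[2-(tert-butyldimethylsilyloxy)-5-methoxy-3-methylphenyl]but-3-en-2-one F7.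
- The kinetic lithium enolate of F5 (LiN(i-Pr)2, 3.2 equiv, −78 °C) adds 1,2 to F7 to give (E)-6-[2-(tert-butyldimethylsilyloxy)-5-methoxy-3-methylphenyl]-1-[(1S,2S)-2-(1,4-dihydroxy-4-methylpent-2-yn-1-yl)-1,2-dimethylcyclopentyl]-4-hydroxy-4-methylhex-5-en-2-one F8.
- TsOH-catalysed dehydration gives the tert-butyldimethylsilyl ether of 19 F9, and Bu4NF returns 19.

**Further compounds**
F1 | step 4 | (1S,5R)-1,5-dimethyl-3-(trimethylsilyloxy)bicyclo[3.3.0]oct-2-ene | C1[C@@]2(C)CCC[C@@]2(C)C=C1O[Si](C)(C)C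
F2 | step 4 | 2-[(1R,2R)-2-formyl-1,2-dimethylcyclopentyl]acetic acid | OC(=O)C[C@@]1(C)CCC[C@@]1(C)C=O
F3 | step 4 | N,N-dimethyl-1-phenylethylammonium 2-[(1S,2S)-2-formyl-1,2-dimethylcyclopentyl]acetate (amine stereocentre left unspecified in the SMILES of F3 and F4) | CC([NH+](C)C)c1ccccc1.[O-]C(=O)C[C@]1(C)CCC[C@]1(C)C=O
F4 | step 4 | N,N-dimethyl-1-phenylethylammonium 2-[(1R,2R)-2-formyl-1,2-dimethylcyclopentyl]acetate | CC([NH+](C)C)c1ccccc1.[O-]C(=O)C[C@@]1(C)CCC[C@@]1(C)C=O
F5 | step 9 | 1-[(1S,2S)-2-(1,4-dihydroxy-4-methylpent-2-yn-1-yl)-1,2-dimethylcyclopentyl]propan-2-one (carbinol epimers) | CC(=O)C[C@]1(C)CCC[C@]1(C)C(O)C#CC(C)(C)O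
F6 | step 9 | (E)-4-(2-hydroxy-5-methoxy-3-methylphenyl)but-3-en-2-one | COc1cc(C)c(O)c(/C=C/C(C)=O)c1
F7 | step 9 | (E)-4-[2-(tert-butyldimethylsilyloxy)-5-methoxy-3-methylphenyl]but-3-en-2-one | COc1cc(C)c(O[Si](C)(C)C(C)(C)C)c(/C=C/C(C)=O)c1
F8 | step 9 | (E)-6-[2-(tert-butyldimethylsilyloxy)-5-methoxy-3-methylphenyl]-1-[(1S,2S)-2-(1,4-dihydroxy-4-methylpent-2-yn-1-yl)-1,2-dimethylcyclopentyl]-4-hydroxy-4-methylhex-5-en-2-one (epimer mixture at both carbinols) | COc1cc(C)c(O[Si](C)(C)C(C)(C)C)c(/C=C/C(C)(O)CC(=O)C[C@]2(C)CCC[C@]2(C)C(O)C#CC(C)(C)O)c1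
F9 | step 9 | (3E,5E)-6-[2-(tert-butyldimethylsilyloxy)-5-methoxy-3-methylphenyl]-1-[(1S,2S)-2-(1,4-dihydroxy-4-methylpent-2-yn-1-yl)-1,2-dimethylcyclopentyl]-4-methylhexa-3,5-dien-2-one | COc1cc(C)c(O[Si](C)(C)C(C)(C)C)c(/C=C/C(C)=C/C(=O)C[C@]2(C)CCC[C@]2(C)C(O)C#CC(C)(C)O)c1
F10 | step 10 | 1-[(1S,2S)-2-(1,4-dihydroxy-4-methylpent-2-yn-1-yl)-1,2-dimethylcyclopentyl]-3-[(2S)-6-methoxy-2,8-dimethyl-2H-chromen-2-yl]propan-2-one | COc1cc(C)c2c(c1)C=C[C@](C)(CC(=O)C[C@]1(C)CCC[C@]1(C)C(O)C#CC(C)(C)O)O2
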